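## Analysis of the target

The target 16 is a 3',8''-linked biflavanone. Flavanone unit 1 has benzo ring A (C4a–C8a), pyranone ring C (O1, C2, C3, C4) and aryl ring B (C1'–C6'); flavanone unit 2 has benzo ring D (C4a''–C8a''), pyranone ring F (O1''–C4'') and the 4-hydroxyphenyl ring E (C1'''–C6'''). The units are joined by the biaryl bond C3'–C8''. There are two stereocentres, C2 and C2'', both S; they lie seven bonds apart on opposite sides of the biaryl bond, so neither can direct the other and each has to be set by a reagent. Each is a benzylic carbon bound to the ring oxygen and β to the C4 (C4'') ketone, so it epimerises in base by enolisation at C3 and retro-oxa-Michael opening to the 2'-hydroxychalcone. The bond C3'–C8'' carries three ortho oxygen substituents (C4'–OH, C7''–OMe, O1'') and is hard to make. Ring D is a fully differentiated phloroglucinol (C5''–OH free, C7''–OMe, C8a''–O in ring F, aryl at C8'' and not at C6''), and only one of the six phenolic oxygens is methylated. The feature the route is built on: each stereocentre holds an aryl ring through a C–C bond, C2–C1' (ring B) and C2''–C1''' (ring E), and ring B is the hub (C1' to C2, C3' to C8''). Without these two bonds, rings C and F are flat, achiral, base-stable 4H-chromen-4-ones.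

## Retrosynthetic reasoning

16 is traced back to its penta-O-benzyl ether 15 by cutting five O–benzyl bonds. Hydrogenolysis is neutral, so it cannot open rings C and F. The C7'' methyl ether is the only ether that has to stay. Benzyl ethers are inert to the palladium and rhodium steps, and the benzyl group on O5 and O5'' removes the chelated acidic phenol that would slow the chromone acceptors.

15 is cut at C2–C1' and at C2''–C1''' (key disconnection) into the chromone boronic acid 8, the chromone 12 and the arylboronic acid 13. This cut removes both stereocentres at once and turns rings C and F into flat chromones. Both bonds are of the same kind (aryl to the β-carbon of a benzopyranone), so one chiral catalyst can make both in one flask, through the mono-adduct 14. Cutting at the biaryl bond or at the ring C–O bonds would instead leave the stereocentres to be made separately or under reversible conditions. The forward reaction has to deliver each aryl group to the Re face of C2 and of C2'', and the boron of 8 has to add to 12 rather than to the chromone of a second molecule of 8 or of 14.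

8 is traced back to the aryl chloride 7 (C1'–B from C1'–Cl). The chloride is a latent boron that survives the biaryl coupling and is unmasked only when the donor function is needed.

7 is cut at the biaryl bond C8''–C3' into the 8-iodochromone 5 and the boronic acid 6. The hindered bond is made on an achiral chromone, where hot aqueous base cannot damage a stereocentre. Iodide in 5 against chloride in 6 secures a single coupling.

5 is traced back through the enaminone 4 to the iodoacetophenone 3, then to the mono-benzyl ether 2 and the symmetric acetophenone 1. Ring F is cut at O1''–C2'' and C2''–C3'' (one carbon added at the acetyl methyl group, closure by the phenol oxygen). Which hydroxyl closes the ring decides whether the aryl ends at C8'' or C6''. The oxygens are therefore differentiated at the start: the two equivalent hydroxyls of 1 give 2 with one free hydroxyl, and iodine is placed ortho to that hydroxyl in 3.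

12 is traced back in the same way through the enaminone 11 to the dibenzyl ether 10 and to 9.

## Alternatives that were turned down

Alternative 1: the textbook cut, the biaryl bond C3'–C8'' made last. The forward key step is a Suzuki–Miyaura coupling of the enantioenriched 8-iodoflavanone A1 with the enantioenriched 3'-boronate A2, followed by debenzylation of 15. It was turned down for three reasons. Both partners already hold their stereocentre, and a tri-ortho-substituted coupling needs aqueous base at 80–100 °C. These are the conditions for C3–H deprotonation and E1cB loss of the C8a phenoxide, and re-closure of the chalcone is not stereoselective. The iodide of A1 is flanked by OMe, O1'' and the nearby C2'' aryl group, so the slow coupling lengthens the exposure. Each half also needs its own asymmetric sequence, which makes the route clearly longer and puts the hardest bond at the end, where failure costs most.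

Alternative 2: cut O1–C2 and O1''–C2'' to the bis(2'-hydroxychalcone) A3. The forward key step is a double catalytic asymmetric intramolecular oxa-Michael addition (6-endo-trig) that closes rings C and F and sets both centres. It was turned down because the cyclisation of a plain 2'-hydroxychalcone is reversible and close to thermoneutral when the phenol is chelated to the ketone and a 6'-alkoxy group is present, as both halves of A3 require. Chiral bases and hydrogen-bond donors reach high selectivity only with an extra ester at C3 that activates the enone and blocks the reverse reaction. That means two carbons to add and remove on each half, and the products racemise under the same catalysts by ring opening. A3 itself needs two different Claisen–Schmidt condensations in strong base on a biaryl that holds both a methyl ketone and an aldehyde, which costs masking steps.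

Alternative 3: the biomimetic cut, C3'–C8'' made by dehydrogenative coupling of two intact flavanones, A4 ((2S)-naringenin) and A5 ((2S)-sakuranetin), to give 16 in one step. The forward key step is one-electron oxidation of the ring B phenol of A4 (anodic or with a hypervalent iodine reagent in a fluorinated alcohol) and attack by C8'' of A5. It was turned down because the selectivity cannot be defended. Ring B of A4 and ring E of A5 are the same 4-hydroxyphenyl group. Rings A and D each offer two nucleophilic positions (C6/C8 and C6''/C8''), and ring A of A4 is the richer one. C–O coupling and homo-coupling compete. Protecting groups that would remove part of this ambiguity bring back the step count and still leave C6'' against C8''.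

Key step: step 8

Assumption 1: the biaryl bond C3'–C8'' (three ortho substituents, none of them large) is taken as not configurationally stable; the target defines no axial descriptor, so the axis is not controlled.

Assumption 2: the (S)-configured biaryl bisphosphine is assumed to give 2S, by the quadrant model that holds for cyclic enones; the hand is to be confirmed once on the 1:1 adduct of 12 and 13, a simple flavanone whose sign of rotation identifies it.

## Route

Step 1
Reactants: 1 1-(2,6-dihydroxy-4-methoxyphenyl)ethanone
Product: 2 1-[2-(benzyloxy)-6-hydroxy-4-methoxyphenyl]ethanone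
Conditions: BnBr (1.05 equiv), K2CO3 (1.1 equiv), acetone, reflux
Reagents that add atoms: benzyl bromide, BrCc1ccccc1
Why: Williamson etherification; the two hydroxyls of 1 are equivalent, and after the first alkylation the remaining one is held in the hydrogen bond to the acetyl carbonyl and is much less nucleophilic, so the reaction should stop at the mono-ether.

Step 2
Reactants: 2 1-[2-(benzyloxy)-6-hydroxy-4-methoxyphenyl]ethanone
Product: 3 1-[6-(benzyloxy)-2-hydroxy-3-iodo-4-methoxyphenyl]ethanone
Conditions: NIS (1.05 equiv), TFA (cat.), CH2Cl2, 0 °C to rt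
Reagents that add atoms: N-iodosuccinimide, O=C1CCC(=O)N1I
Why: Electrophilic aromatic iodination; the position ortho to the free hydroxyl (between OH and OMe) is less shielded than the one between OMe and OBn and is the usual site of attack in 2-hydroxy-4,6-dialkoxyacetophenones, which puts iodine next to the oxygen that becomes O1'', at the future C8''.

Step 3
Reactants: 3 1-[6-(benzyloxy)-2-hydroxy-3-iodo-4-methoxyphenyl]ethanone
Product: 5 5-(benzyloxy)-8-iodo-7-methoxy-4H-chromen-4-one, via enaminone 4 (not isolated)
Conditions: Me2NCH(OMe)2, toluene, 95 °C; then conc. HCl, CH2Cl2, rt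
Reagents that add atoms: N,N-dimethylformamide dimethyl acetal, COC(OC)N(C)C
Why: Enaminone formation at the acetyl methyl group, then acid-promoted addition of the phenol oxygen and loss of dimethylamine (standard chromone synthesis from a 2-hydroxyacetophenone); the acetal carbon becomes C2'', and only the hydroxyl next to iodine is free to close ring F.

Step 4
Reactants: 5 5-(benzyloxy)-8-iodo-7-methoxy-4H-chromen-4-one; 6 [2-(benzyloxy)-5-chlorophenyl]boronic acid
Product: 7 5-(benzyloxy)-8-[2-(benzyloxy)-5-chlorophenyl]-7-methoxy-4H-chromen-4-one
Conditions: Pd(PPh3)4 (8 mol %), K2CO3 (2 M aq.), DME, 85 °C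
Reagents that add atoms: none
Why: Suzuki–Miyaura coupling; zerovalent palladium with triphenylphosphine inserts into the C8''–I bond of 5 and leaves the electron-rich aryl chloride alone, and the coupling is run on the achiral chromone, so the hot aqueous base needed for the tri-ortho-substituted biaryl cannot harm a stereocentre.

Step 5
Reactants: 7 5-(benzyloxy)-8-[2-(benzyloxy)-5-chlorophenyl]-7-methoxy-4H-chromen-4-one
Product: 8 {4-(benzyloxy)-3-[5-(benzyloxy)-7-methoxy-4-oxo-4H-chromen-8-yl]phenyl}boronic acid
Conditions: B2(OH)4 (3 equiv), Pd(OAc)2 (3 mol %), XPhos (6 mol %), KOAc (3 equiv), EtOH, 80 °C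
Reagents that add atoms: tetrahydroxydiboron, OB(O)B(O)O
Why: Miyaura borylation of an aryl chloride in its diboronic acid variant; the bulky dialkylbiarylphosphine allows oxidative addition into the electron-rich C1'–Cl bond, the free boronic acid needed for the base-free key step is formed directly, and acetate is too weak a base to open the chromone.

Step 6
Reactants: 9 1-(2,4,6-trihydroxyphenyl)ethanone
Product: 10 1-[2,4-bis(benzyloxy)-6-hydroxyphenyl]ethanone
Conditions: BnBr (2.1 equiv), K2CO3 (2.2 equiv), DMF, rt
Reagents that add atoms: benzyl bromide, BrCc1ccccc1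
Why: Williamson etherification; the para hydroxyl (most acidic, not chelated) reacts first, then one ortho hydroxyl, and the last one stays chelated to the carbonyl and free for ring closure.

Step 7
Reactants: 10 1-[2,4-bis(benzyloxy)-6-hydroxyphenyl]ethanone
Product: 12 5,7-bis(benzyloxy)-4H-chromen-4-one, via enaminone 11 (not isolated)
Conditions: Me2NCH(OMe)2, toluene, 95 °C; then conc. HCl, CH2Cl2, rt
Reagents that add atoms: N,N-dimethylformamide dimethyl acetal, COC(OC)N(C)C
Why: Same enaminone formation and acid-promoted cyclisation as in step 3; the acetal carbon becomes C2 of ring C.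

Step 8
Reactants: 8 {4-(benzyloxy)-3-[5-(benzyloxy)-7-methoxy-4-oxo-4H-chromen-8-yl]phenyl}boronic acid; 12 5,7-bis(benzyloxy)-4H-chromen-4-one; 13 [4-(benzyloxy)phenyl]boronic acid
Product: 15 (2S)-5,7-bis(benzyloxy)-2-{4-(benzyloxy)-3-[(2S)-5-(benzyloxy)-2-[4-(benzyloxy)phenyl]-7-methoxy-4-oxochroman-8-yl]phenyl}chroman-4-one, via mono-adduct 14 (not isolated)
Conditions: [Rh(OH)(cod)]2 (3 mol %), (S)-MeO-F12-BIPHEP (6.6 mol %), toluene/H2O 10:1, 35 °C; 12 (3 equiv) in the flask, 8 (1 equiv, in THF) added over 3 h; then 13 (6 equiv), 35 °C
Reagents that add atoms: none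
Why: The hydroxo complex of monovalent rhodium with the bisphosphine transmetalates with the arylboronic acid, the chromone C2=C3 bond inserts into the aryl–rhodium bond (aryl to C2, rhodium to C3 as an oxa-π-allyl enolate), and water protonates the enolate and returns the hydroxo complex. The closest known reaction type is the rhodium/biaryl-bisphosphine-catalysed asymmetric 1,4-addition of arylboronic acids to 5,7-dioxygenated chromones that gives 2-arylchroman-4-ones; here it is run twice in one flask with one catalyst charge. No ring is closed: rings C and F are already present as flat chromones, and the step forms the bonds C2–C1' (first stage, giving 14) and C2''–C1''' (second stage). Both stereocentres are set by the ligand alone: the twofold-symmetric, electron-poor bisphosphine (2,2'-bis[bis(3,4,5-trifluorophenyl)phosphino]-6,6'-dimethoxybiphenyl) blocks one enantioface of each chromone, so the aryl group is delivered to the Re face of C2 and of C2'' (order O1 > C3 > H), which is S at both; the two sites are seven bonds apart, so there is no matched or mismatched pairing. The first selectivity needed is that the aryl–rhodium species from 8 adds to 12 and not to the chromone of 8 or of 14: this rests on the threefold excess of 12, on the slow addition of 8, on the shielding of C2'' by the twisted ring B at C8'', and on the fact that intramolecular addition is impossible because C1' and C2'' are bridged through a meta-phenylene. The second is that ring F of 14 is fully arylated: the excess of 13 secures this and at the same time consumes the remaining 12 as its 1:1 adduct with 13, which is much smaller than 15 and should separate easily. The neutral, base-free medium at 35 °C should keep the rhodium enolates from retro-oxa-Michael opening and the finished C2 centre of 14 from epimerising during the second stage. Because two independent enantioselective events are combined, most of the minor hand at either centre ends up in a diastereomer of 15 that chromatography can remove, so the enantiomeric purity of 15 should exceed that of a single addition.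

Step 9
Reactants: 15 (2S)-5,7-bis(benzyloxy)-2-{4-(benzyloxy)-3-[(2S)-5-(benzyloxy)-2-[4-(benzyloxy)phenyl]-7-methoxy-4-oxochroman-8-yl]phenyl}chroman-4-one
Product: 16 (2S)-5,7-dihydroxy-2-{4-hydroxy-3-[(2S)-5-hydroxy-2-(4-hydroxyphenyl)-7-methoxy-4-oxochroman-8-yl]phenyl}chroman-4-one
Conditions: H2 (1 atm), 10% Pd/C, THF/MeOH 1:1, rt
Reagents that add atoms: none
Why: Hydrogenolysis of the five aryl benzyl ethers under neutral conditions; the C7'' methyl ether is inert, no base is present so C2 and C2'' keep their configuration, and the reaction is stopped at the calculated uptake to spare the C4 and C4'' ketones and the benzylic C2–O1 and C2''–O1'' bonds.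

## Compound list

1 | 1-(2,6-dihydroxy-4-methoxyphenyl)ethanone | CC(=O)c1c(O)cc(OC)cc1O | starting material
2 | 1-[2-(benzyloxy)-6-hydroxy-4-methoxyphenyl]ethanone | CC(=O)c1c(O)cc(OC)cc1OCc1ccccc1 | intermediate
3 | 1-[6-(benzyloxy)-2-hydroxy-3-iodo-4-methoxyphenyl]ethanone | CC(=O)c1c(O)c(I)c(OC)cc1OCc1ccccc1 | intermediate
4 | (E)-1-[6-(benzyloxy)-2-hydroxy-3-iodo-4-methoxyphenyl]-3-(dimethylamino)prop-2-en-1-one | CN(C)/C=C/C(=O)c1c(O)c(I)c(OC)cc1OCc1ccccc1 | intermediate
5 | 5-(benzyloxy)-8-iodo-7-methoxy-4H-chromen-4-one | COc1cc(OCc2ccccc2)c2c(=O)ccoc2c1I | intermediate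
6 | [2-(benzyloxy)-5-chlorophenyl]boronic acid | OB(O)c1cc(Cl)ccc1OCc1ccccc1 | starting material
7 | 5-(benzyloxy)-8-[2-(benzyloxy)-5-chlorophenyl]-7-methoxy-4H-chromen-4-one | COc1cc(OCc2ccccc2)c2c(=O)ccoc2c1-c1cc(Cl)ccc1OCc1ccccc1 | intermediate
8 | {4-(benzyloxy)-3-[5-(benzyloxy)-7-methoxy-4-oxo-4H-chromen-8-yl]phenyl}boronic acid | COc1cc(OCc2ccccc2)c2c(=O)ccoc2c1-c1cc(B(O)O)ccc1OCc1ccccc1 | intermediate
9 | 1-(2,4,6-trihydroxyphenyl)ethanone | CC(=O)c1c(O)cc(O)cc1O | starting material
10 | 1-[2,4-bis(benzyloxy)-6-hydroxyphenyl]ethanone | CC(=O)c1c(O)cc(OCc2ccccc2)cc1OCc1ccccc1 | intermediate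
11 | (E)-1-[2,4-bis(benzyloxy)-6-hydroxyphenyl]-3-(dimethylamino)prop-2-en-1-one | CN(C)/C=C/C(=O)c1c(O)cc(OCc2ccccc2)cc1OCc1ccccc1 | intermediate
12 | 5,7-bis(benzyloxy)-4H-chromen-4-one | O=c1ccoc2cc(OCc3ccccc3)cc(OCc3ccccc3)c12 | intermediate
13 | [4-(benzyloxy)phenyl]boronic acid | OB(O)c1ccc(OCc2ccccc2)cc1 | starting material
14 | (2S)-5,7-bis(benzyloxy)-2-{4-(benzyloxy)-3-[5-(benzyloxy)-7-methoxy-4-oxo-4H-chromen-8-yl]phenyl}chroman-4-one | COc1cc(OCc2ccccc2)c2c(=O)ccoc2c1-c1cc([C@@H]3CC(=O)c4c(OCc5ccccc5)cc(OCc5ccccc5)cc4O3)ccc1OCc1ccccc1 | intermediate
15 | (2S)-5,7-bis(benzyloxy)-2-{4-(benzyloxy)-3-[(2S)-5-(benzyloxy)-2-[4-(benzyloxy)phenyl]-7-methoxy-4-oxochroman-8-yl]phenyl}chroman-4-one | COc1cc(OCc2ccccc2)c2c(c1-c1cc([C@@H]3CC(=O)c4c(OCc5ccccc5)cc(OCc5ccccc5)cc4O3)ccc1OCc1ccccc1)O[C@H](c1ccc(OCc3ccccc3)cc1)CC2=O | intermediate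
16 | (2S)-5,7-dihydroxy-2-{4-hydroxy-3-[(2S)-5-hydroxy-2-(4-hydroxyphenyl)-7-methoxy-4-oxochroman-8-yl]phenyl}chroman-4-one (CNP0237714.1) | COc1cc(O)c2c(c1-c1cc([C@@H]3CC(=O)c4c(O)cc(O)cc4O3)ccc1O)O[C@H](c1ccc(O)cc1)CC2=O | target

## Step count and least certain steps

Total step count: 9. Longest linear sequence: 7 steps (1, 2, 3, 4, 5, 8, 9); steps 6 and 7 form the side branch to 12.

Step 8 (key step). Most likely to go wrong: as 14 builds up, the aryl–rhodium species from 8 may add to the chromone of 14 or of 8 (oligomerisation), and the limiting boronic acid 8 may be lost by protodeboronation at the aryl–rhodium stage. Fallback: donor and acceptor are never present in the same molecule. Setting out from 7, addition of 13 under the same rhodium catalyst should give (2S)-5-(benzyloxy)-8-[2-(benzyloxy)-5-chlorophenyl]-2-[4-(benzyloxy)phenyl]-7-methoxychroman-4-one F1. Palladium-catalysed borylation with tetrahydroxydiboron as in step 5 should give {4-(benzyloxy)-3-[(2S)-5-(benzyloxy)-2-[4-(benzyloxy)phenyl]-7-methoxy-4-oxochroman-8-yl]phenyl}boronic acid F2. Rhodium-catalysed addition of F2 to an excess of 12 comes back to the route at 15. This costs one more isolated step and uses only known reaction types.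

Step 4. Most likely to go wrong: slow coupling at the tri-ortho-substituted axis, which leaves time for hydroxide attack at C2'' of the chromone (ring opening) and for protodeboronation of 6. Fallback: the biaryl bond is made before ring F exists. Setting out from 3, whose phenoxide is stable to the base, Suzuki–Miyaura coupling with 6 should give 1-[6-(benzyloxy)-3-[2-(benzyloxy)-5-chlorophenyl]-2-hydroxy-4-methoxyphenyl]ethanone F3. The formamide acetal should give the enaminone (E)-1-[6-(benzyloxy)-3-[2-(benzyloxy)-5-chlorophenyl]-2-hydroxy-4-methoxyphenyl]-3-(dimethylamino)prop-2-en-1-one F4, and acid closes ring F, coming back to the route at 7.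

Step 5. Most likely to go wrong: transfer reduction by the diboron/ethanol/palladium system (hydrodechlorination, or reduction of the C2''=C3'' bond) and loss of the free boronic acid on isolation. Fallback: aprotic borylation and a separate unmasking. Setting out from 7, bis(pinacolato)diboron with Pd2(dba)3/XPhos and KOAc in dioxane should give 5-(benzyloxy)-8-[2-(benzyloxy)-5-(4,4,5,5-tetramethyl-1,3,2-dioxaborolan-2-yl)phenyl]-7-methoxy-4H-chromen-4-one F5, which can be purified on silica. NaIO4/NH4OAc in aqueous acetone cleaves the pinacol ester and comes back to the route at 8.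

Step 2. Most likely to go wrong: poor regioselectivity, with iodination para to the free hydroxyl (between the two ethers) or twofold iodination. Fallback: ring F is closed first and iodine is introduced when no free hydroxyl is left to direct the attack. Setting out from 2, the formamide acetal should give (E)-1-[2-(benzyloxy)-6-hydroxy-4-methoxyphenyl]-3-(dimethylamino)prop-2-en-1-one F6, and acid should give 5-(benzyloxy)-7-methoxy-4H-chromen-4-one F7. NIS/TFA should then iodinate C8, which lies between the methoxy group and the tied-back ring oxygen and is less hindered than C6 between the two ethers, coming back to the route at 5.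

Step 9. Most likely to go wrong: over-reduction during the long exposure that five benzyl groups need (hydrogenolysis of the benzylic C2–O1 and C2''–O1'' bonds to dihydrochalcones, or reduction of the ketones). Fallback: Lewis-acid debenzylation in place of hydrogenolysis. Setting out from 15, BCl3 with pentamethylbenzene as cation scavenger in CH2Cl2 at −78 °C should remove the aryl benzyl ethers and leave the C7'' methyl ether, which is not peri to a carbonyl group. It comes back at 16 and makes no new compound (F0).

## Further compounds

F1 | step 8 | (2S)-5-(benzyloxy)-8-[2-(benzyloxy)-5-chlorophenyl]-2-[4-(benzyloxy)phenyl]-7-methoxychroman-4-one | COc1cc(OCc2ccccc2)c2c(c1-c1cc(Cl)ccc1OCc1ccccc1)O[C@H](c1ccc(OCc3ccccc3)cc1)CC2=O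
F2 | step 8 | {4-(benzyloxy)-3-[(2S)-5-(benzyloxy)-2-[4-(benzyloxy)phenyl]-7-methoxy-4-oxochroman-8-yl]phenyl}boronic acid | COc1cc(OCc2ccccc2)c2c(c1-c1cc(B(O)O)ccc1OCc1ccccc1)O[C@H](c1ccc(OCc3ccccc3)cc1)CC2=O
F3 | step 4 | 1-[6-(benzyloxy)-3-[2-(benzyloxy)-5-chlorophenyl]-2-hydroxy-4-methoxyphenyl]ethanone | CC(=O)c1c(O)c(-c2cc(Cl)ccc2OCc2ccccc2)c(OC)cc1OCc1ccccc1
F4 | step 4 | (E)-1-[6-(benzyloxy)-3-[2-(benzyloxy)-5-chlorophenyl]-2-hydroxy-4-methoxyphenyl]-3-(dimethylamino)prop-2-en-1-one | CN(C)/C=C/C(=O)c1c(O)c(-c2cc(Cl)ccc2OCc2ccccc2)c(OC)cc1OCc1ccccc1
F5 | step 5 | 5-(benzyloxy)-8-[2-(benzyloxy)-5-(4,4,5,5-tetramethyl-1,3,2-dioxaborolan-2-yl)phenyl]-7-methoxy-4H-chromen-4-one | COc1cc(OCc2ccccc2)c2c(=O)ccoc2c1-c1cc(B2OC(C)(C)C(C)(C)O2)ccc1OCc1ccccc1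
F6 | step 2 | (E)-1-[2-(benzyloxy)-6-hydroxy-4-methoxyphenyl]-3-(dimethylamino)prop-2-en-1-one | CN(C)/C=C/C(=O)c1c(O)cc(OC)cc1OCc1ccccc1
F7 | step 2 | 5-(benzyloxy)-7-methoxy-4H-chromen-4-one | COc1cc(OCc2ccccc2)c2c(=O)ccoc2c1
F0 | step 9 | none | none
A1 | alternative 1 | (2S)-5-(benzyloxy)-2-[4-(benzyloxy)phenyl]-8-iodo-7-methoxychroman-4-one | COc1cc(OCc2ccccc2)c2c(c1I)O[C@H](c1ccc(OCc3ccccc3)cc1)CC2=O
A2 | alternative 1 | (2S)-5,7-bis(benzyloxy)-2-[4-(benzyloxy)-3-(4,4,5,5-tetramethyl-1,3,2-dioxaborolan-2-yl)phenyl]chroman-4-one | CC1(C)OB(OC1(C)C)c1cc(ccc1OCc1ccccc1)[C@@H]1CC(=O)c2c(OCc3ccccc3)cc(OCc3ccccc3)cc2O1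
A3 | alternative 2 | (E)-1-[2,4-bis(benzyloxy)-6-hydroxyphenyl]-3-{4-(benzyloxy)-3-[4-(benzyloxy)-3-{(E)-3-[4-(benzyloxy)phenyl]prop-2-enoyl}-2-hydroxy-6-methoxyphenyl]phenyl}prop-2-en-1-one | O=C(/C=C/c1ccc(OCc2ccccc2)c(c1)-c1c(OC)cc(OCc2ccccc2)c(C(=O)/C=C/c2ccc(OCc3ccccc3)cc2)c1O)c1c(O)cc(OCc2ccccc2)cc1OCc1ccccc1
A4 | alternative 3 | (2S)-5,7-dihydroxy-2-(4-hydroxyphenyl)chroman-4-one ((2S)-naringenin) | Oc1ccc(cc1)[C@@H]1CC(=O)c2c(O)cc(O)cc2O1
A5 | alternative 3 | (2S)-5-hydroxy-2-(4-hydroxyphenyl)-7-methoxychroman-4-one ((2S)-sakuranetin) | Oc1ccc(cc1)[C@@H]1CC(=O)c2c(O)cc(OC)cc2O1
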